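**Plan**
Ring numbering used below: C1 (carbinol bearing the ester), C2 (tertiary carbinol), C3 (ketone), C4, C5, C6(Me)=C7, C8 (enone ketone), C9 (isopropyl), C10.
Cuts: (i) the ester C1–O–acyl bond; (ii) the ring bond C3–C4, made by intramolecular Nozaki–Hiyama–Kishi addition of a C4 (Z)-alkenyl iodide to a C3 aldehyde (C4=C5 is hydrogenated afterwards); (iii) C7–C8, made by intermolecular Nozaki–Hiyama–Kishi coupling; (iv) the C3···C8 gap, which is the C1–C6 bond of (S)-carvone.
Enabling feature: the C3/C8 1,6-dione frames the chain C3–C2–C1–C10–C9–C8, which with its C2 methyl and C9 isopropyl is the six-membered ring of carvone opened between C=O and CH2. C3 sits next to the quaternary C2, so it can be carried as a non-enolisable aldehyde, and C4–C8 can be carried as five contiguous sp2 carbons that preorganise the ten-membered ring.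
Forward order: carvone → isopropyl enone → trans-epoxide → trans-diol → silyl enol ether → ozonolysis (C3 ester, C8 aldehyde) → union with a C5 iodo-enyne → (Z)-iodide → keto-aldehyde → ten-membered ring → hydrogenation, oxidation, desilylation → esterification with the epoxy acid.
Stereochemistry: C9 from (S)-carvone; C1 and C2 by substrate control (epoxidation anti to isopropyl, then SN2 hydrolysis at the β-carbon); C6=C7 (E) from syn-carboalumination; the oxirane from Sharpless asymmetric epoxidation of (Z)-2-methylbut-2-en-1-ol.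

Key step: step 13

Remark: the carbinol carbons formed without control in steps 8 and 13 are carried as epimer mixtures, since both become ketones (steps 12 and 15).

**Route**

Step 1
Reactants: 1 (S)-(+)-carvone
Product: 2 (5S)-2-methyl-5-(propan-2-yl)cyclohex-2-en-1-one
Conditions: H2 (1 atm), RhCl(PPh3)3 (2 mol%), benzene, rt
Reagents that add atoms: none
Why: Homogeneous hydrogenation with RhCl(PPh3)3 should reduce the unhindered 1,1-disubstituted isopropenyl alkene much faster than the trisubstituted conjugated ring alkene, leaving the enone and the carvone stereocentre intact.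

Step 2
Reactants: 2 (5S)-2-methyl-5-(propan-2-yl)cyclohex-2-en-1-one
Product: 3 (1S,4S,6S)-1-methyl-4-(propan-2-yl)-7-oxabicyclo[4.1.0]heptan-2-one (oxirane trans to isopropyl)
Conditions: 30% H2O2, NaOH (0.2 equiv), MeOH, 0 °C
Reagents that add atoms: hydrogen peroxide, OO
Why: Weitz–Scheffer epoxidation, in which hydroperoxide adds axially to the enone β-carbon on the face opposite the isopropyl group and the enolate closes the oxirane on that same face, sets both oxirane carbons trans to isopropyl.

Step 3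
Reactants: 3 (1S,4S,6S)-1-methyl-4-(propan-2-yl)-7-oxabicyclo[4.1.0]heptan-2-one
Product: 4 (2S,3R,5S)-2,3-dihydroxy-2-methyl-5-(propan-2-yl)cyclohexan-1-one
Conditions: HClO4 (cat.), THF/H2O, rt
Reagents that add atoms: water, O
Why: Acid-catalysed epoxide hydrolysis, in which water should attack the secondary β-carbon (not the quaternary, carbonyl-deactivated α-carbon) anti to the oxirane oxygen, inverts that carbon (hydroxyl cis to isopropyl) and retains the tertiary C–O bond, giving the trans-diol.

Step 4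
Reactants: 4 (2S,3R,5S)-2,3-dihydroxy-2-methyl-5-(propan-2-yl)cyclohexan-1-one
Product: 5 (3R,5R,6S)-6-methyl-3-(propan-2-yl)-1,5,6-tris[(triethylsilyl)oxy]cyclohex-1-ene
Conditions: Et3SiOTf (3.5 equiv), Et3N (5 equiv), CH2Cl2, 0 °C to rt
Reagents that add atoms: triethylsilyl trifluoromethanesulfonate, CC[Si](CC)(CC)OS(=O)(=O)C(F)(F)F
Why: Silyl triflate and amine base should silylate both hydroxyls and, by soft enolisation, convert the ketone into its silyl enol ether, which can only form toward the CH2 side because the other α-carbon is quaternary.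

Step 5
Reactants: 5 (3R,5R,6S)-6-methyl-3-(propan-2-yl)-1,5,6-tris[(triethylsilyl)oxy]cyclohex-1-ene
Product: 8 methyl (2S,3R,5R)-2-methyl-6-oxo-5-(propan-2-yl)-2,3-bis[(triethylsilyl)oxy]hexanoate, via methoxy hydroperoxide silyl ester 6 (not isolated), via aldehyde acid 7 (not isolated)
Conditions: O3, CH2Cl2/MeOH, −78 °C; Me2S, −78 °C to rt; then Me3SiCHN2, 0 °C
Reagents that add atoms: ozone, [O-][O+]=O; methanol, CO (methoxy group of intermediate 6 only); trimethylsilyldiazomethane, C[Si](C)(C)C=[N+]=[N-]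
Why: Ozonolysis of the silyl enol ether cleaves the ring into an aldehyde (future C8) and a silyl ester (future C3) at different oxidation levels, and reductive work-up, methanolysis and diazoalkane esterification should give the aldehyde ester without touching the three stereocentres.

Step 6
Reactants: 9 1,4-bis(trimethylsilyl)buta-1,3-diyne
Product: 11 (buta-1,3-diyn-1-yl)trimethylsilane, via lithium butadiynide 10 (not isolated)
Conditions: MeLi·LiBr (1.0 equiv), Et2O, rt; aq. NH4Cl
Reagents that add atoms: none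
Why: Nucleophilic desilylation by methyllithium at one silicon gives the lithium butadiynide, which resists a second attack and is protonated on work-up.

Step 7
Reactants: 11 (buta-1,3-diyn-1-yl)trimethylsilane
Product: 13 [(3E)-4-iodo-3-methylbut-3-en-1-yn-1-yl]trimethylsilane, via alkenylalane 12 (not isolated)
Conditions: AlMe3 (2 equiv), Cp2ZrCl2 (0.25 equiv), CH2Cl2, rt; then I2, THF, −30 °C
Reagents that add atoms: trimethylaluminium, C[Al](C)C; iodine, II
Why: Negishi zirconium-catalysed carboalumination adds methyl and aluminium syn across the terminal alkyne with methyl on the internal carbon, and iodinolysis of the C–Al bond with retention gives the (E)-alkenyl iodide.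

Step 8
Reactants: 8 methyl (2S,3R,5R)-2-methyl-6-oxo-5-(propan-2-yl)-2,3-bis[(triethylsilyl)oxy]hexanoate; 13 [(3E)-4-iodo-3-methylbut-3-en-1-yn-1-yl]trimethylsilane
Product: 14 methyl (2S,3R,5R,7E)-6-hydroxy-2,8-dimethyl-5-(propan-2-yl)-2,3-bis[(triethylsilyl)oxy]-10-(trimethylsilyl)dec-7-en-9-ynoate (C6 epimers)
Conditions: CrCl2 (4 equiv), NiCl2 (1 mol%), DMSO, rt
Reagents that add atoms: none
Why: In this Nozaki–Hiyama–Kishi coupling the alkenylchromium should add only to the aldehyde, with retention of the E geometry and without epimerising the adjacent stereocentre under non-basic conditions; the new carbinol centre is uncontrolled and is oxidised in step 12.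

Step 9
Reactants: 14 methyl (2S,3R,5R,7E)-6-hydroxy-2,8-dimethyl-5-(propan-2-yl)-2,3-bis[(triethylsilyl)oxy]-10-(trimethylsilyl)dec-7-en-9-ynoate
Product: 15 methyl (2S,3R,5R,7E)-6-hydroxy-10-iodo-2,8-dimethyl-5-(propan-2-yl)-2,3-bis[(triethylsilyl)oxy]dec-7-en-9-ynoate
Conditions: N-iodosuccinimide (1.2 equiv), AgNO3 (10 mol%), DMF, rt, dark
Reagents that add atoms: N-iodosuccinimide, O=C1CCC(=O)N1I
Why: Silver-catalysed iododesilylation should replace the alkynyl silyl group by iodine through the silver acetylide, leaving the silyl ethers on oxygen untouched.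

Step 10
Reactants: 15 methyl (2S,3R,5R,7E)-6-hydroxy-10-iodo-2,8-dimethyl-5-(propan-2-yl)-2,3-bis[(triethylsilyl)oxy]dec-7-en-9-ynoate
Product: 16 methyl (2S,3R,5R,7E,9Z)-6-hydroxy-10-iodo-2,8-dimethyl-5-(propan-2-yl)-2,3-bis[(triethylsilyl)oxy]deca-7,9-dienoate
Conditions: 2-nitrobenzenesulfonyl hydrazide (3 equiv), Et3N, THF/i-PrOH, rt
Reagents that add atoms: none
Why: Diimide made in the flask transfers two hydrogens suprafacially to the iodoalkyne, which should give the (Z)-alkenyl iodide while the trisubstituted alkene reacts far more slowly.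

Step 11
Reactants: 16 methyl (2S,3R,5R,7E,9Z)-6-hydroxy-10-iodo-2,8-dimethyl-5-(propan-2-yl)-2,3-bis[(triethylsilyl)oxy]deca-7,9-dienoate
Product: 17 (2R,3R,5R,7E,9Z)-10-iodo-2,8-dimethyl-5-(propan-2-yl)-2,3-bis[(triethylsilyl)oxy]deca-7,9-diene-1,6-diol (C6 epimers)
Conditions: i-Bu2AlH (4 equiv), CH2Cl2, −78 to −20 °C; aq. Rochelle salt
Reagents that add atoms: none
Why: Hydride reduction of the methyl ester to the primary alcohol should leave the alkenyl iodide and silyl ethers untouched at low temperature (the C2 descriptor changes by priority only).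

Step 12
Reactants: 17 (2R,3R,5R,7E,9Z)-10-iodo-2,8-dimethyl-5-(propan-2-yl)-2,3-bis[(triethylsilyl)oxy]deca-7,9-diene-1,6-diol
Product: 18 (2S,3R,5R,7E,9Z)-10-iodo-2,8-dimethyl-6-oxo-5-(propan-2-yl)-2,3-bis[(triethylsilyl)oxy]deca-7,9-dienal
Conditions: Dess–Martin periodinane (3 equiv), NaHCO3, CH2Cl2, 0 °C to rt
Reagents that add atoms: none
Why: Buffered Dess–Martin oxidation should convert the primary alcohol into the non-enolisable aldehyde and the dienylic alcohol into the dienone in one operation, removing the uncontrolled carbinol centre without epimerising the ketone α-carbon.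

Step 13
Reactants: 18 (2S,3R,5R,7E,9Z)-10-iodo-2,8-dimethyl-6-oxo-5-(propan-2-yl)-2,3-bis[(triethylsilyl)oxy]deca-7,9-dienal
Product: 19 (2E,4Z,7R,8R,10R)-6-hydroxy-3,7-dimethyl-10-(propan-2-yl)-7,8-bis[(triethylsilyl)oxy]cyclodeca-2,4-dien-1-one (C6 epimers)
Conditions: CrCl2 (10 equiv), NiCl2 (0.1 equiv), DMSO, rt, slow addition of 18 to reach about 2 mM
Reagents that add atoms: none
Why: Divalent chromium reduces NiCl2 to zerovalent nickel, which inserts into the C–I bond with retention, and transmetalation gives a (Z)-alkenyl species of trivalent chromium that adds 1,2 to the aldehyde carbon to forge C3–C4. The closest known reaction type is the intramolecular Nozaki–Hiyama–Kishi closure of medium carbocycles from alkenyl iodide aldehydes. The ten-membered ring closes in a 10-exo-trig mode, the aldehyde oxygen staying outside the ring. The new C3 carbinol centre forms without useful control (at most a Felkin-type bias from the C2 silyloxy group) and does not matter, because step 15 oxidises it. The step needs chemoselectivity for the aldehyde over the dienone carbonyl, which alkenylchromium reagents show, and ring closure over oligomerisation, which high dilution and the (2E,4Z)-dienone segment should secure: five contiguous sp2 carbons leave few rotatable ring bonds and the Z geometry turns the C–Cr bond back toward the aldehyde. The aldehyde has no α-hydrogen (quaternary C2), so it can neither enolise nor epimerise while it waits.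

Step 14
Reactants: 19 (2E,4Z,7R,8R,10R)-6-hydroxy-3,7-dimethyl-10-(propan-2-yl)-7,8-bis[(triethylsilyl)oxy]cyclodeca-2,4-dien-1-one
Product: 20 (2E,7R,8R,10R)-6-hydroxy-3,7-dimethyl-10-(propan-2-yl)-7,8-bis[(triethylsilyl)oxy]cyclodec-2-en-1-one (C6 epimers)
Conditions: H2 (1 atm), RhCl(PPh3)3 (10 mol%), benzene, rt
Reagents that add atoms: none
Why: RhCl(PPh3)3 should hydrogenate the cis-disubstituted ring alkene and leave the trisubstituted carbonyl-conjugated alkene, the same selectivity as in step 1; any allylic alcohol isomerisation would give ketone 21 directly and so converges after step 15.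

Step 15
Reactants: 20 (2E,7R,8R,10R)-6-hydroxy-3,7-dimethyl-10-(propan-2-yl)-7,8-bis[(triethylsilyl)oxy]cyclodec-2-en-1-one
Product: 21 (2E,7S,8R,10R)-3,7-dimethyl-10-(propan-2-yl)-7,8-bis[(triethylsilyl)oxy]cyclodec-2-ene-1,6-dione
Conditions: Dess–Martin periodinane (1.5 equiv), NaHCO3, CH2Cl2, rt
Reagents that add atoms: none
Why: Dess–Martin oxidation of the secondary alcohol gives the second ketone and erases the carbinol centre made in step 13 (the descriptor at the silyloxy-bearing quaternary carbon changes by priority only).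

Step 16
Reactants: 21 (2E,7S,8R,10R)-3,7-dimethyl-10-(propan-2-yl)-7,8-bis[(triethylsilyl)oxy]cyclodec-2-ene-1,6-dione
Product: 22 (2E,7S,8R,10R)-7,8-dihydroxy-3,7-dimethyl-10-(propan-2-yl)cyclodec-2-ene-1,6-dione
Conditions: HF·pyridine, pyridine, THF, 0 °C to rt
Reagents that add atoms: none
Why: Buffered fluoride cleavage of both silyl ethers avoids the basic conditions that could epimerise the ketone α-carbon or trigger retro-aldol cleavage; the E-enone keeps the 1,6-dione from transannular aldol closure because any bicyclic product would hold a trans alkene in a ring of seven or fewer atoms.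

Step 17
Reactants: 23 angelic acid, (2Z)-2-methylbut-2-enoic acid
Product: 24 (2Z)-2-methylbut-2-en-1-ol
Conditions: LiAlH4, Et2O, 0 °C to rt; Fieser work-up
Reagents that add atoms: none
Why: Hydride reduction of the carboxylic acid to the allylic alcohol should proceed with retention of the Z geometry.

Step 18
Reactants: 24 (2Z)-2-methylbut-2-en-1-ol
Product: 25 [(2S,3R)-2,3-dimethyloxiran-2-yl]methanol
Conditions: Ti(OiPr)4 (10 mol%), L-(+)-diethyl tartrate (12 mol%), t-BuOOH (2 equiv), 4 Å molecular sieves, CH2Cl2, −20 °C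
Reagents that add atoms: tert-butyl hydroperoxide, CC(C)(C)OO
Why: In the Sharpless asymmetric epoxidation the titanium tartrate complex of L-(+)-diethyl tartrate should deliver oxygen to the alkene face that gives the (2S,3R)-epoxy alcohol, and the cis relation of hydroxymethyl and C3 methyl follows from the Z alkene.

Step 19
Reactants: 25 [(2S,3R)-2,3-dimethyloxiran-2-yl]methanol
Product: 26 (2R,3R)-2,3-dimethyloxirane-2-carboxylic acid
Conditions: RuCl3 (2 mol%), NaIO4 (3 equiv), CCl4/MeCN/H2O, rt
Reagents that add atoms: water, O; sodium periodate, [Na+].[O-]I(=O)(=O)=O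
Why: RuO4 generated catalytically should oxidise the primary alcohol to the acid without opening the oxirane; the C2 descriptor changes from S to R by priority only.

Step 20
Reactants: 22 (2E,7S,8R,10R)-7,8-dihydroxy-3,7-dimethyl-10-(propan-2-yl)cyclodec-2-ene-1,6-dione; 26 (2R,3R)-2,3-dimethyloxirane-2-carboxylic acid
Product: 28 (1R,2S,6E,9R)-2-hydroxy-2,6-dimethyl-3,8-dioxo-9-(propan-2-yl)cyclodec-6-en-1-yl (2R,3R)-2,3-dimethyloxirane-2-carboxylate, via mixed anhydride 27 (not isolated)
Conditions: 26, 2,4,6-trichlorobenzoyl chloride, Et3N, toluene, rt; then 22, DMAP, toluene, rt to 40 °C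
Reagents that add atoms: 2,4,6-trichlorobenzoyl chloride, O=C(Cl)c1c(Cl)cc(Cl)cc1Cl (in intermediate 27 only)
Why: In the Yamaguchi esterification DMAP attacks the less hindered aliphatic carbonyl of the mixed anhydride and the acylpyridinium should acylate the secondary hydroxyl selectively over the tertiary one, with retention at the carbinol carbon because its C–O bond is not broken.

**Compound list**
1 | (S)-(+)-carvone, (5S)-2-methyl-5-(prop-1-en-2-yl)cyclohex-2-en-1-one | CC1=CC[C@@H](CC1=O)C(C)=C | starting material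
2 | (5S)-2-methyl-5-(propan-2-yl)cyclohex-2-en-1-one | CC1=CC[C@@H](CC1=O)C(C)C | intermediate
3 | (1S,4S,6S)-1-methyl-4-(propan-2-yl)-7-oxabicyclo[4.1.0]heptan-2-one | C1[C@@H](C(C)C)C[C@@H]2O[C@]2(C)C1=O | intermediate
4 | (2S,3R,5S)-2,3-dihydroxy-2-methyl-5-(propan-2-yl)cyclohexan-1-one | C1[C@@H](C(C)C)C[C@@H](O)[C@](C)(O)C1=O | intermediate
5 | (3R,5R,6S)-6-methyl-3-(propan-2-yl)-1,5,6-tris[(triethylsilyl)oxy]cyclohex-1-ene | C=1[C@@H](C(C)C)C[C@@H](O[Si](CC)(CC)CC)[C@](C)(O[Si](CC)(CC)CC)C=1O[Si](CC)(CC)CC | intermediate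
6 | triethylsilyl (2S,3R,5R)-6-hydroperoxy-6-methoxy-2-methyl-5-(propan-2-yl)-2,3-bis[(triethylsilyl)oxy]hexanoate | COC(OO)[C@@H](C(C)C)C[C@@H](O[Si](CC)(CC)CC)[C@](C)(O[Si](CC)(CC)CC)C(=O)O[Si](CC)(CC)CC | intermediate
7 | (2S,3R,5R)-2-methyl-6-oxo-5-(propan-2-yl)-2,3-bis[(triethylsilyl)oxy]hexanoic acid | O=C[C@@H](C(C)C)C[C@@H](O[Si](CC)(CC)CC)[C@](C)(O[Si](CC)(CC)CC)C(=O)O | intermediate
8 | methyl (2S,3R,5R)-2-methyl-6-oxo-5-(propan-2-yl)-2,3-bis[(triethylsilyl)oxy]hexanoate | O=C[C@@H](C(C)C)C[C@@H](O[Si](CC)(CC)CC)[C@](C)(O[Si](CC)(CC)CC)C(=O)OC | intermediate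
9 | 1,4-bis(trimethylsilyl)buta-1,3-diyne | C[Si](C)(C)C#CC#C[Si](C)(C)C | starting material
10 | lithium 4-(trimethylsilyl)buta-1,3-diyn-1-ide | [Li]C#CC#C[Si](C)(C)C | intermediate
11 | (buta-1,3-diyn-1-yl)trimethylsilane | C#CC#C[Si](C)(C)C | intermediate
12 | dimethyl[(1E)-2-methyl-4-(trimethylsilyl)but-1-en-3-yn-1-yl]alumane | C[Al](C)/C=C(C)/C#C[Si](C)(C)C | intermediate
13 | [(3E)-4-iodo-3-methylbut-3-en-1-yn-1-yl]trimethylsilane | I/C=C(C)/C#C[Si](C)(C)C | intermediate
14 | methyl (2S,3R,5R,7E)-6-hydroxy-2,8-dimethyl-5-(propan-2-yl)-2,3-bis[(triethylsilyl)oxy]-10-(trimethylsilyl)dec-7-en-9-ynoate, C6 epimers | C[Si](C)(C)C#C/C(C)=C/C(O)[C@@H](C(C)C)C[C@@H](O[Si](CC)(CC)CC)[C@](C)(O[Si](CC)(CC)CC)C(=O)OC | intermediate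
15 | methyl (2S,3R,5R,7E)-6-hydroxy-10-iodo-2,8-dimethyl-5-(propan-2-yl)-2,3-bis[(triethylsilyl)oxy]dec-7-en-9-ynoate, C6 epimers | IC#C/C(C)=C/C(O)[C@@H](C(C)C)C[C@@H](O[Si](CC)(CC)CC)[C@](C)(O[Si](CC)(CC)CC)C(=O)OC | intermediate
16 | methyl (2S,3R,5R,7E,9Z)-6-hydroxy-10-iodo-2,8-dimethyl-5-(propan-2-yl)-2,3-bis[(triethylsilyl)oxy]deca-7,9-dienoate, C6 epimers | I/C=C\C(C)=C\C(O)[C@@H](C(C)C)C[C@@H](O[Si](CC)(CC)CC)[C@](C)(O[Si](CC)(CC)CC)C(=O)OC | intermediate
17 | (2R,3R,5R,7E,9Z)-10-iodo-2,8-dimethyl-5-(propan-2-yl)-2,3-bis[(triethylsilyl)oxy]deca-7,9-diene-1,6-diol, C6 epimers | I/C=C\C(C)=C\C(O)[C@@H](C(C)C)C[C@@H](O[Si](CC)(CC)CC)[C@](C)(O[Si](CC)(CC)CC)CO | intermediate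
18 | (2S,3R,5R,7E,9Z)-10-iodo-2,8-dimethyl-6-oxo-5-(propan-2-yl)-2,3-bis[(triethylsilyl)oxy]deca-7,9-dienal | I/C=C\C(C)=C\C(=O)[C@@H](C(C)C)C[C@@H](O[Si](CC)(CC)CC)[C@](C)(O[Si](CC)(CC)CC)C=O | intermediate
19 | (2E,4Z,7R,8R,10R)-6-hydroxy-3,7-dimethyl-10-(propan-2-yl)-7,8-bis[(triethylsilyl)oxy]cyclodeca-2,4-dien-1-one, C6 epimers | CC(C)[C@H]1C[C@@H](O[Si](CC)(CC)CC)[C@](C)(O[Si](CC)(CC)CC)C(O)/C=C\C(C)=C\C1=O | intermediate
20 | (2E,7R,8R,10R)-6-hydroxy-3,7-dimethyl-10-(propan-2-yl)-7,8-bis[(triethylsilyl)oxy]cyclodec-2-en-1-one, C6 epimers | C/C1=C\C(=O)[C@@H](C(C)C)C[C@@H](O[Si](CC)(CC)CC)[C@](C)(O[Si](CC)(CC)CC)C(O)CC1 | intermediate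
21 | (2E,7S,8R,10R)-3,7-dimethyl-10-(propan-2-yl)-7,8-bis[(triethylsilyl)oxy]cyclodec-2-ene-1,6-dione | C/C1=C\C(=O)[C@@H](C(C)C)C[C@@H](O[Si](CC)(CC)CC)[C@](C)(O[Si](CC)(CC)CC)C(=O)CC1 | intermediate
22 | (2E,7S,8R,10R)-7,8-dihydroxy-3,7-dimethyl-10-(propan-2-yl)cyclodec-2-ene-1,6-dione | C/C1=C\C(=O)[C@@H](C(C)C)C[C@@H](O)[C@](C)(O)C(=O)CC1 | intermediate
23 | angelic acid, (2Z)-2-methylbut-2-enoic acid | C/C=C(/C)C(=O)O | starting material
24 | (2Z)-2-methylbut-2-en-1-ol | C/C=C(/C)CO | intermediate
25 | [(2S,3R)-2,3-dimethyloxiran-2-yl]methanol | OC[C@]1(C)O[C@@H]1C | intermediate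
26 | (2R,3R)-2,3-dimethyloxirane-2-carboxylic acid | OC(=O)[C@]1(C)O[C@@H]1C | intermediate
27 | (2R,3R)-2,3-dimethyloxirane-2-carboxylic 2,4,6-trichlorobenzoic anhydride | Clc1cc(Cl)cc(Cl)c1C(=O)OC(=O)[C@]1(C)O[C@@H]1C | intermediate
28 | (1R,2S,6E,9R)-2-hydroxy-2,6-dimethyl-3,8-dioxo-9-(propan-2-yl)cyclodec-6-en-1-yl (2R,3R)-2,3-dimethyloxirane-2-carboxylate | C/C1=C\C(=O)[C@@H](C(C)C)C[C@@H](OC(=O)[C@]2(C)O[C@@H]2C)[C@](C)(O)C(=O)CC1 | target

**Count**
Total steps: 20. Longest linear sequence: 15 steps (steps 1–5, 8–16 and 20).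

**Steps most likely to fail**

Step 13. Intermolecular addition (oligomerisation) may outrun closure of the ten-membered ring, or the alkenyl metal may lose its Z geometry so that the chain end can no longer reach the aldehyde and protodeiodination takes over. The fallback closes the same ring by olefin metathesis at C4=C5 and sets out from 17. Reductive deiodination with Bu3SnH and Pd(PPh3)4 (cat.) in THF should give the terminal diene diol F1. Dess–Martin oxidation should give the diene keto-aldehyde F2. Intermolecular Nozaki–Hiyama–Kishi vinylation of the aldehyde (vinyl bromide, CrCl2, NiCl2 cat., DMSO) should give the divinyl carbinol F3. Ring-closing metathesis with the second-generation Grubbs catalyst RuCl2(=CHPh)(PCy3)(SIMes) in dilute CH2Cl2 at reflux should then close the ring with loss of ethene, the ring size enforcing the Z alkene, and the route is rejoined at 19.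

Step 14. Chemoselectivity may be lost, either by over-reduction of the trisubstituted enone alkene or by failure to reduce a ring alkene shielded by the neighbouring silyloxy groups; reversible hydride addition could also scramble alkene geometry. The fallback replaces hydrogen addition by polar hydride delivery and sets out from 19. Dess–Martin oxidation should give the cross-conjugated dienedione F4. Conjugate reduction with [(Ph3P)CuH]6 in benzene at rt should then deliver hydride to the less substituted β-carbon of the (Z)-enone only (the β,β-disubstituted enone terminus being much slower), and protonation of the copper enolate rejoins the route at 21.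

Step 20. Acylation of the hindered secondary hydroxyl may be slow, leaving time for transannular hemiketal formation of the free diol onto the C8 ketone, base-induced retro-aldol cleavage of the C1–C2 bond, or epimerisation at C9. The fallback acylates before the tertiary hydroxyl is freed and sets out from 21. Mild acid methanolysis (pyridinium p-toluenesulfonate, MeOH/CH2Cl2, 0 °C) should remove the less hindered secondary silyl ether first and give the mono-silyl alcohol F5. Yamaguchi esterification with 26 through 27 should give the silyl-protected ester F6. HF·pyridine should then cleave the tertiary silyl ether and arrive at 28.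

**Further compounds**
F1 | step 13 | (2R,3R,5R,7E)-2,8-dimethyl-5-(propan-2-yl)-2,3-bis[(triethylsilyl)oxy]deca-7,9-diene-1,6-diol, C6 epimers | C=C/C(C)=C/C(O)[C@@H](C(C)C)C[C@@H](O[Si](CC)(CC)CC)[C@](C)(O[Si](CC)(CC)CC)CO
F2 | step 13 | (2S,3R,5R,7E)-2,8-dimethyl-6-oxo-5-(propan-2-yl)-2,3-bis[(triethylsilyl)oxy]deca-7,9-dienal | C=C/C(C)=C/C(=O)[C@@H](C(C)C)C[C@@H](O[Si](CC)(CC)CC)[C@](C)(O[Si](CC)(CC)CC)C=O
F3 | step 13 | (3E,6R,8R,9R)-10-hydroxy-3,9-dimethyl-6-(propan-2-yl)-8,9-bis[(triethylsilyl)oxy]dodeca-1,3,11-trien-5-one, C10 epimers | C=C/C(C)=C/C(=O)[C@@H](C(C)C)C[C@@H](O[Si](CC)(CC)CC)[C@](C)(O[Si](CC)(CC)CC)C(O)C=C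
F4 | step 14 | (2E,4Z,7S,8R,10R)-3,7-dimethyl-10-(propan-2-yl)-7,8-bis[(triethylsilyl)oxy]cyclodeca-2,4-diene-1,6-dione | CC(C)[C@H]1C[C@@H](O[Si](CC)(CC)CC)[C@](C)(O[Si](CC)(CC)CC)C(=O)/C=C\C(C)=C\C1=O
F5 | step 20 | (2E,7S,8R,10R)-8-hydroxy-3,7-dimethyl-10-(propan-2-yl)-7-[(triethylsilyl)oxy]cyclodec-2-ene-1,6-dione | C/C1=C\C(=O)[C@@H](C(C)C)C[C@@H](O)[C@](C)(O[Si](CC)(CC)CC)C(=O)CC1
F6 | step 20 | (1R,2S,6E,9R)-2,6-dimethyl-3,8-dioxo-9-(propan-2-yl)-2-[(triethylsilyl)oxy]cyclodec-6-en-1-yl (2R,3R)-2,3-dimethyloxirane-2-carboxylate | C/C1=C\C(=O)[C@@H](C(C)C)C[C@@H](OC(=O)[C@]2(C)O[C@@H]2C)[C@](C)(O[Si](CC)(CC)CC)C(=O)CC1
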